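The time asked about, 20 min, lies 5.00 min beyond the last reading of the oak flask, so the first question is whether oak still moves. Oak is the flask asked about, and the earlier cedar run differs from it in free catalyst.

common to all: starting material 0.10 M; temperature 90 °C
- oak: partner 0.25 M; free catalyst 4.1 mM; the very flask that is asked about, followed so far
- cedar: partner 0.25 M; free catalyst 8.2 mM; run made earlier
- flask: partner 0.250 M; free catalyst 4.1 mM; time 20 min

- oak (time / min: target / %): 2.50: 49.8; 5.00: 61.1; 6.00: 60.5; 10.0: 58.7; 12.0: 60.7; 15.0: 59.6
- cedar (time / min: target / %): 0.417: 25.5; 1.00: 50.4; 2.00: 73.9; 3.00: 73.1; 4.00: 75.8; 6.00: 75.9; 8.00: 75.4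

(scatter of a reading: 1 percentage point)

- target that was removed still counts
- the earlier runs do not show what temperature does; that part of a forecast is a guess
- additions bring no volume worth counting

- target, in percent of the starting material first charged, at 20 min
- what to do for the largest gain in target; "none" if nothing gains more than 2 percentage points (Friday's / Saturday's / Wednesday's / Thursday's / Tuesday's / none)
- target present, with what was taken out counted in, in percent of the starting material first charged, after Friday's
- target present, with what was taken out counted in, in percent of the starting material first charged, after Thursday's

- Friday's: at 20 min raise the temperature by 20 K, then wait 40 min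
- Saturday's: at 20 min add free catalyst, 100% of the amount charged, then wait 40 min
- Wednesday's: at 20 min take out 90% of the target then present, then wait 40 min
- Thursday's: at 20 min add partner, 50.0% of the amount charged, then wait 40 min
- Tuesday's: change nothing and wait 40 min more

Down the oak column, target climbs to 61.1% by 5.00 min, then wanders by about its scatter around 60.1%. Down the cedar column, target stops the same way from 2.00 min, around 74.8%. Across the columns, the cedar stop stands higher than the oak stop, and a catalyst does not shift an equilibrium, so these stops are no equilibrium.

Take the even split, target against the rest at one to one, as the zero of the scale. Oak reads odds of 1.51 and cedar 2.97, twice the odds on twice the catalyst. Odds in step with the catalyst suggest a catalysed route competing with a route that needs no catalyst. Dividing each charge by its odds gives 2.72 mM for oak and 2.76 mM for cedar, with a mean of 2.74 mM. This is the even-split level: the free catalyst charge at which, on this reading, target and the rest would stand at one to one. The share of target is then the charge over the charge plus this level.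

Starting material was not measured, and a flat target is read here as a sign that the division is over. This reckoning therefore keeps oak at 60.1% at 20 min and expects no option to gain 2 percentage points, though what heat does remains a guess.

The forecast gives 60% (59% to 61%), none as the best choice, 60% after Friday's and 60% after Thursday's: “Nothing remains to convert, so extra partner, catalyst, heat or removal should gain nothing.”

The simulation gives 60.1%, none as the best choice, 60.1% after Friday's and 60.1% after Thursday's.

    starting material + free catalyst ⇌ catalyst intermediate A (K = 696 M⁻¹, k = 8.21 M⁻¹ s⁻¹, Ea = 48.0 kJ mol⁻¹, ΔH = −15.0 kJ mol⁻¹)
    partner + catalyst intermediate A → catalyst intermediate B (k = 1.04 M⁻¹ s⁻¹, Ea = 56.0 kJ mol⁻¹)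
    catalyst intermediate B → free catalyst + target (k = 1.01 s⁻¹, Ea = 88.0 kJ mol⁻¹)
    free catalyst → spent catalyst (k = 6.73 × 10⁻⁵ s⁻¹, Ea = 117 kJ mol⁻¹)
    starting material + target → side product (k = 0.0999 M⁻¹ s⁻¹, Ea = 47.0 kJ mol⁻¹)
    partner ⇌ dormant form (K = 0.160, k = 0.0122 s⁻¹, Ea = 104 kJ mol⁻¹, ΔH = −20.0 kJ mol⁻¹)
    (constants at 90 °C)

In the oak flask, the even-split level puts target at 59.9%. The table at 20.0 min holds 60.1% target and 39.9% side product, with 0% of the starting material free. The route without catalyst turns out to be starting material meeting target, so each side product holds two units of starting material, one of them target already made. The neighbouring flask is charged with 2.50 mM of free catalyst, everything else as in the recipe, and the same level puts its target at 47.7%. At 20.0 min that neighbour holds 0% of its starting material free and 51.3% side product, and its target stands at 48.7%.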